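6 questions stood on 3 flasks, oak, birch and alder: which holds more of the starting material at the end, target or side product B, and how much target stands.

    starting material + rival reagent → side product A (k1 = 0.00341 L mol⁻¹ s⁻¹)
    starting material + partner → target (k2 = 0.0509 L mol⁻¹ s⁻¹)
    starting material + target ⇌ idle adduct, settled at all times (K3 = 7.52 L mol⁻¹)
    starting material + target → side product B (k4 = 0.0460 L mol⁻¹ s⁻¹)
    rival reagent → decomposed reagent (k5 = 0.00728 s⁻¹)

| flask | starting material | partner | rival reagent | time |
|---|---|---|---|---|
| oak | 0.050 M | 0.200 M | 0.125 M | 2.0 min |
| birch | 0.050 M | 0.0900 M | 0.125 M | 2.0 min |
| alder | 0.050 M | 0.140 M | 0.125 M | 2.0 min |

* which of the two there is more of at the end, counted by the starting material in each, oak (target / side product B)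
* which of the two there is more of at the end, counted by the starting material in each, birch (target / side product B)
* which of the two there is more of at the end, counted by the starting material in each, alder (target / side product B)
* target at the end, in percent of the starting material charged, oak
* target at the end, in percent of the starting material charged, birch
* target at the end, in percent of the starting material charged, alder

- in percentages every species weighs as the starting material in it: one idle adduct or side product B counts as two
- for target the idle adduct is counted in
- in an amount of target, one idle adduct counts as one target
- run time (oak): 2.0 min

I began with the making of target by itself. With the partner held at its charge the step is pseudo-first-order, and in birch its exponent, rate constant times partner times time, was 0.550, which put target at 42.3 %.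

Then I added the rival reagent. It decays while it works, so its exponent over the run was 0.0341, far smaller than birch's main exponent, and target made in birch eased to 41.6 %.

Next came the loss to side product B, and here I divided one rate by the other. Free starting material stands in both rates, so it and time drop out: target lost per target made is simply free target divided by the amount of free target at which loss equals making. I called that amount the break-even target, the making constant times partner over the loss constant, 0.0996 M in birch. It is larger than the charge of starting material, so with the partner at its charge the ratio stayed below one. The ratio climbs from zero as target grows, so I took half its end value as its mean, which left 37.3 % in birch.

Last I added the idle adduct. Taking target over the run as half of what was made, I let the balance divide the free starting material, and so my exponent, by 1.08. Target made in birch fell to 39.4 %, and the rule, with target made still counted as free, left 35.5 %, with side product B, which holds starting material twice over, at 7.78 %.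

The same steps gave oak, with a break-even target of 0.221 M, 65.2 % made and 60.4 % kept. Alder, at 0.155 M, gave 53.1 % made and 48.6 % kept. The larger of the two was target in oak, target in birch and target in alder. I had held the partner at its charge, and it falls as target forms, so I expected my target figures to lean high.

The forecast gave target 56.3 % in oak, 33 % in birch and 45.2 % in alder, each below my figure , on this ground: “Free and bound material must be kept apart.”

The flasks gave target against side product B as 57.2 % to 7.59 % in oak, 33.1 % to 5.67 % in birch and 45.7 % to 6.94 % in alder. In birch the making of target used starting material 13 times as fast as the loss to side product B at 0.785 min and 5.8 times as fast at 2.00 min; the break-even target, scaled to the 80 % of partner left, over the 0.0138 M of free target gives 5.78. Birch's neighbour with 0.020 M of starting material has the same break-even target at its charge of partner, and its side product B, for which my birch figure scaled by the charge gives 3.11 %, stood at 2.86 %.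

(The constants used here were chosen freely; no experiment stands behind them.)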